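If D has to dissolve before X can form, the ratio of X to L must start from nothing, since none of D is in solution at the start.

common to all: J 0.50 M; D 47 mM (held)
- Wednesday's: Q 24 mM; run made earlier
- flask: Q 16 mM; time 15 d

Wednesday's run (percent of the J charged)

| time / d | X / % | L / % | J / % |
|---|---|---|---|
| 0.833 | 6.7 | 37.6 | 53.7 |
| 1.67 | 11.5 | 57.6 | 27.1 |
| 2.50 | 13.7 | 71.8 | 14.9 |
| 3.00 | 15.1 | 74.7 | 10.8 |
| 4.00 | 16.0 | 79.6 | 4.9 |
| 5.00 | 15.8 | 81.4 | 1.9 |

(standard deviation of a reading: 1 percentage point)

* ratio of X to L at 3.0 h
* ratio of X to L at 15 d

- at the start none of D is in solution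
- no earlier run changes the charge of Q; that part of a forecast is a guess

Yet Wednesday's first reading of this ratio, the selectivity, is 0.178, and the last 3 readings pooled give 0.199. Wednesday's flask, which began with none of D in solution, seems to show nearly its late ratio by the first sampling. This is how I reckon it, and you can check each step.

1. Suppose L forms steadily and X starts after a delay. The first reading then falls short of the late ratio by a fraction equal to the delay over the time elapsed, so the delay in Wednesday's flask is 0.0870 d. It is a rough figure, as readings scatter by 1 percentage point. But it is far shorter than the time of that first reading, so the sampling came too late to show it.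

2. No run changes Q. My guess is that the ratio follows the Q charged, which gives the ratio per unit of Q, 8.29 M⁻¹.

3. With 16 mM of Q, this guess puts the late ratio of the new flask at 0.133.

4. So early, a sharp start is too crude, so I let the rate of X climb exponentially to its late value, with the delay as its time constant, which gives the same shortfall late on. I keep the delay, D being held at 47 mM in both flasks. At 3.0 h the new flask then stands at a fraction 0.469 of its late ratio, or 0.0623.

The forecast gives 0.19 (0.11 to 0.26) at 3.0 h and 0.19 (0.13 to 0.25) at 15 d, with the grounds “parallel paths from J with fixed selectivity”, and stands higher than my reckoning at both times.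

The flask gives 0.0693 at 3.0 h and 0.145 at 15 d, against my 0.0623 and 0.133. It ends with X at 12.6 % and L at 87.3 % of the J charged.

    E + Z → Q + X (k = 70.0 M⁻¹ h⁻¹)
    G → L (k = 0.527 h⁻¹)
    D ⇌ E, rate k3*(csat - [E]) (kL = 0.308 h⁻¹)
    J + Q → Q + G (k = 1.35 M⁻¹ h⁻¹)
    Q + G ⇌ Z (K = 1.89 M⁻¹, k = 32.3 M⁻¹ h⁻¹)

Take the ratio per unit of Q, 8.29 M⁻¹, to a neighbouring flask, the same but with 6.40 mM of Q. With the same delay fraction it gives 0.0249 at 3.0 h and 0.0531 at 15 d. That neighbouring flask gives 0.0285 and 0.0615, and ends with X at 5.52 %.

The earlier runs and the new flask are simulated with made-up constants.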